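Percentages of the charge mislead when runs of different charge are laid side by side.

| setting | elm | larch | flask |
|---|---|---|---|
| solid substrate | 5 mM | 20 mM | 10 mM |
| remark | run made earlier | run made earlier |  |
| time |  |  | 2.5 min |

| run | time / min | solid substrate / % | target / % |
|---|---|---|---|
| elm | 0.500 | 53.2 | 5.4 |
| elm | 1.00 | 35.0 | 10.9 |
| elm | 1.50 | 23.0 | 13.6 |
| elm | 2.00 | 13.3 | 15.2 |
| elm | 2.50 | 5.8 | 17.4 |
| larch | 0.200 | 93.3 | 0 |
| larch | 0.667 | 86.4 | 1.6 |
| larch | 1.33 | 81.9 | 3.7 |
| larch | 2.00 | 78.7 | 4.0 |
| larch | 2.50 | 76.2 | 4.3 |

(readings scatter by 0.3 percentage points)

- a species is counted by the solid substrate in it: one target counts as two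
- given per volume of solution although it is solid: solid substrate
- the numbers in the tables scatter by 0.3 percentage points (one standard deviation)
- at the start none of the solid substrate is in solution
- what has only dissolved of solid substrate counts as not reacted
- the reaction counts as stopped when no species that holds the solid substrate changes by six tenths of a point or more over the second half of the time

1. which holds at 2.5 min: what has brought the reaction to rest, or that it has not come to rest (for what has run out or reacted, a solid counts together with what of it has only dissolved) (all of the solid substrate has reacted / it is still moving / forward and back rates have come level)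
2. part of the solid substrate that has turned into other species by 2.5 min (what has only dissolved does not count)
3. amount of target at 2.5 min, in percent of the solid substrate charged

By 2.50 min the elm run shows 5.8% of its solid substrate left and the larch run 76.2%, which looks like a much faster elm run. In concentration, however, elm lost 4.71 mM and larch 4.76 mM. Since these match, the solid loss, the concentration of solid substrate gone by that time while solid remains, stands at 4.73 mM. The charge enters at zero order. Target matches too, at 0.865 mM counted as solid substrate.

In the larch run the loss curve opens at a mean 6.70 mM min⁻¹ over the first 0.200 min, then bends, and from 1.33 min to 2.50 min it climbs at a mean 0.974 mM min⁻¹, more slowly than at the opening, with no level in sight. A line of that slope, drawn back from the solid loss, meets the axis at 2.30 mM, taken as the dissolved stock.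

For this flask, whose charge exceeds the loss, my reckoning leaves 52.6% as solid. It gives 24.4% converted and 8.65% target, with solid still falling 12 percentage points over the last 1.25 min.

The forecast says it is still moving, with conversion 23% (17% to 29%) and target 8.7% (8% to 9.4%), slightly below my conversion: “So while solid remains, the solution stays near saturation and the loading doesn't matter.”

The flask gives this verdict: it is still moving, with conversion 21.7% and target 8.41%, inside the forecast's ranges. At 2.50 min it holds 13.2% of isomer of the product, a species in neither table. The solid loss counts it anyway: 47.3% of the charge reckoned gone stands against 47.3% found, the conversion plus 25.6% of dissolved starting material.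

    2 starting material ⇌ target (K = 78.0 L mol⁻¹, k = 4.70 L mol⁻¹ s⁻¹)
    target ⇌ isomer of the product (K = 2.50, k = 0.0280 s⁻¹)
    starting material → decomposition product (k = 2.90 × 10⁻⁵ s⁻¹)
    solid substrate ⇌ starting material, rate k4*(cs4 - [starting material]) while solid is left; crystals form when [starting material] > cs4 (solubility = 2.80 mM, k = 0.0500 s⁻¹)

A neighbour charged with 17 mM should, by the same solid loss, keep 72.2% as solid and hold 5.09% target. Computed, it keeps 72.2% and holds 4.95%.

The data were generated by integration with constants of no real substance; noise was put on by code.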